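(Readings and results stem from a simulated flask for an exercise.)

The amounts are the same in both earlier runs and the temperatures differ, so the meeting on the south-east flask began with two curves.

in all of them: starting material 0.20 M; free enzyme 0.20 mM

| run | protic impurity | temperature | remark | time |
|---|---|---|---|---|
| south-east | 0.040 M | 5 °C | the very flask that is asked about, followed so far |  |
| west | 0.040 M | −10 °C | run made earlier |  |
| flask | 0.0400 M | 5 °C |  | 1.5 h |

| south-east: time / min | south-east: product / % | west: time / min | west: product / % |
|---|---|---|---|
| 10.0 | 51 | 20.0 | 58 |
| 25.0 | 52 | 50.0 | 62 |
| 50.0 | 55 | 120 | 64 |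
| 80.0 | 59 | 180 | 68 |

(each reading ± 2 percentage points)

- Tuesday's: at 1.5 h raise the temperature by 15 K, then wait 25 min
- Friday's: at 1.5 h take out 90% of the product then present, then wait 25 min
- Saturday's: change nothing and wait 25 min more
- Sunday's: at 1.5 h add free enzyme, 50.0% of the amount charged, then wait 25 min

- product taken out counts as made
- the earlier runs were read with a standard deviation of 2 percentage points
- additions bring no volume worth counting

- product, in percent of the starting material first charged, at 1.5 h
- the option that brings most further product ("none" if no option brings more than 2 percentage points) (Tuesday's / Friday's / Saturday's / Sunday's / none)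
- product present, with what was taken out counted in, in percent of the starting material first charged, after Saturday's
- product present, with what was taken out counted in, in percent of the starting material first charged, after Sunday's

The analyst reported that south-east read 51% after 10.0 min and 59% after 80.0 min: a burst, then a slow creep. She drew the creep through those two readings back to time zero, which put the burst at 49.9%. Carried forward, the creep adds 1.1 percentage points by 1.5 h, so she committed to 60.1% now.

The process chemist proposed one number for the options. Call the shortfall the share of the starting material charged that is not yet product; the worth of a charge is then the number of half-lives of the shortfall that one whole charge of free enzyme buys in its burst, here 0.996.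

West, read the same way, has a burst of 56.7% and a worth of 1.21. That reading is higher than south-east's, so he spoke against Tuesday's. Neither earlier run had product taken out, so Friday's stayed unreckoned.

Assuming that half-lives bought go with the dose, Sunday's 50.0% buys 0.498 of them, which takes 12 points off a shortfall of 39.9%. The chair set this against the 2.9 points that the creep brings in 25 min; Sunday's gain is larger. The minutes therefore record Sunday's at 72.1%, creep not counted, and Saturday's at 63.0%.

The forecast gives 60% now, 63% after Saturday's and 74% after Sunday's, which it names best, above the minutes' Sunday figure, on the ground that “Fresh enzyme should give a new burst before it dies too”.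

The flask gives 60.0% at 1.5 h, and Sunday's brings 10 points, reaching 70.0%, while Saturday's reaches 61.8%.

    free enzyme → unfolded enzyme (k = 1.40 × 10⁻⁴ s⁻¹, Ea = 254 kJ mol⁻¹)
    starting material + free enzyme → product + free enzyme, rate k2*[starting material]*[free enzyme]/(1 + ([starting material]/Km2) + ([product]/Kp2)) (0.270 M, 0.190 M, k = 220 L mol⁻¹ s⁻¹, Ea = 41.0 kJ mol⁻¹)
    2 free enzyme ⇌ resting dimer (K = 1.30 × 10⁶ L mol⁻¹, k = 120 L mol⁻¹ s⁻¹, Ea = 43.0 kJ mol⁻¹, ΔH = −62.0 kJ mol⁻¹)
    starting material + protic impurity → quenched substrate (k = 0.470 L mol⁻¹ s⁻¹, Ea = 43.0 kJ mol⁻¹)
    free enzyme → spent catalyst (k = 0.0120 s⁻¹, Ea = 84.0 kJ mol⁻¹)
    (constants at 5 °C)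

In the flask at 90.0 min the shortfall holds 20.0% starting material and 20.0% quenched substrate, and quenched substrate already stood at 20.0% after 9.00 min, before the first reading at 10.0 min. Set against Saturday's at the same moment, so that the creep drops out, Sunday's took the shortfall down by 0.349 half-lives, against 0.498 reckoned. The same recipe run at 30 °C made 6.99% product by 90.0 min, a charge worth 0.105 half-lives.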